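## The problem

The target (21) is a 3,4-dihydroisocoumarin. Ring A is fused to a six-membered lactone ring whose C3 is a hemiketal carbon bearing a hydroxyl group and the C9 methylene, and C9 carries, through an ester oxygen, the fully substituted ring B acyl group (2,4-dihydroxy-3,5,6-trimethylbenzoyl). There are two stereocentres, C4 (S; benzylic, methyl-bearing) and C3 (R). C3 can open to the C3 ketone and C1 acid and close again, so it is under thermodynamic control of C4. C4 has no neighbour that could direct it and must be set by an enantioselective reaction. C4 is also the fragile point: it is benzylic and α to the masked ketone, so enolisation, dehydration of the lactol, or cyclocondensation of a C1 aldehyde with the C3 ketone through the C4 enol would each erase it. Ring A is pentasubstituted with the C6 and C8 oxygens differentiated (OMe and OH), and ring B is hexasubstituted, so its carboxyl is di-ortho-hindered and a poor acyl donor. The enabling feature is that C3 (ketone level) and C9 (CH2–O–acyl) together are an α-acyloxy methyl ketone, the oxidised and acid-trapped form of a terminal alkyne C3≡C9. Both C–O bonds can therefore be made in one non-basic step in which the hindered acid acts as a nucleophile.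

## Retrosynthesis

**Lactol and protecting groups (21 ⇒ 20 ⇒ 19).** The C1–O2–C3 lactol is opened to keto acid 20. All three phenols and the C1 carboxyl are masked as benzyl groups in 19, so that one neutral hydrogenolysis releases 20, which closes to 21 on its own. A Lewis-acid deprotection at the end was set aside because it would expose the lactol to dehydration. Compound 19 has one stereocentre (C4) and no ring beyond the two arenes.

**Key disconnection (19 ⇒ 12 + 17 + 18).** The C3=O and C9–O bonds are cut together, leading to terminal alkyne 12, ring B acid 17 and the oxygen donor 18. The neighbouring cuts are acylation of a C9 alcohol with 17 (hindered acyl donor) and carboxylate displacement on an α-halo ketone (basic, C4 at risk). The forward reaction must place oxygen on the internal alkyne carbon and trap the C9 gold carbene with the acid before anything else does. For this reason 12 already carries C1 on C8a. A free C8a–H on a dimethoxy-activated ring would be attacked by the carbene, and with C5 methylated and C8a substituted no ring position is within reach.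

**Timing of C1 (9 ⇒ 8 ⇒ 7 ⇒ 6 ⇒ 5).** The C8a–C1 bond is cut at the stage of thioester 5, before any C3 carbonyl exists. Formylating after the ketone is in place would put a C1 aldehyde next to an enolisable C3 ketone under Lewis acid, which invites cyclocondensation through C4. On 5 the same electrophilic substitution is harmless. The C1 carbonyl then differentiates the two methoxy groups by chelation (7 ⇒ 8), and one benzylation (8 ⇒ 9) installs the C8 benzyl ether and the C1 benzyl ester.

**Alkyne (12 ⇒ 10 ⇒ 9).** The C3≡C9 triple bond is traced to the CH2–CHO unit of aldehyde 10 (same carbon count, dehydration through enol nonaflate 11), and 10 to thioester 9. A homologation (one-carbon-shorter α-aryl aldehyde) was avoided because that aldehyde would be configurationally labile.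

**C4 stereocentre and ring A (5 ⇒ 4 ⇒ 3 ⇒ 2 ⇒ 1).** The C4–CH3 bond is cut by conjugate addition of a methyl nucleophile to enethioate 4, which sets C4 catalytically on a simple substrate. Compound 4 comes from aldehyde 3 by Wittig olefination. The C5 methyl of 3 is traced through bromide 2 to 3,5-dimethoxybenzaldehyde 1, using the position that is ortho and para to the two methoxy groups.

**Ring B acid (17 ⇒ 16 ⇒ 15 ⇒ 14 ⇒ 13).** Only the C5'' methyl is missing in commercial resorcylate 13. It is introduced at the sole free ring position by formylation (14) and reduction (15). Benzylation (16) and ester hydrolysis give 17.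

## Roads not taken

**Alternative 1:** Ring A would be built by a Diels–Alder benzannulation, cutting C4a–C5 and C8–C8a. Diene A2 (1,3-dimethoxy-1-(trimethylsilyloxy)penta-1,3-diene) would add to chiral ynoate A3 (benzyl (4S)-4-[(4R)-2,2-dimethyl-1,3-dioxolan-4-yl]pent-2-ynoate), and loss of methanol would give salicylate A1 (benzyl 6-[(1S)-1-[(4R)-2,2-dimethyl-1,3-dioxolan-4-yl]ethyl]-2-hydroxy-4-methoxy-5-methylbenzoate).
- Merits: the whole ring A pattern arrives in one step with C1 in place and the C6 and C8 oxygens already differentiated. In this respect it is better than the chosen plan, which spends four steps (5 to 8) on the same result.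
- Weak points: the cycloaddition must join a methyl-bearing diene terminus to an ynoate carbon carrying an α-branched substituent, which is slow for this diene class. A3 needs two stereocentres, one of which is later destroyed. The endgame still has to acylate the primary alcohol with the hindered ring B acid and oxidise the secondary alcohol next to C4.
- What the chosen plan sets against it: C4 is set catalytically on a simple enethioate, the C3 oxidation level and the C9–O bond arise in one step, and ring B enters as a nucleophile.

**Alternative 2:** The lactol ring would come from oxygen insertion into an indanone. H5IO6 would cleave the ketone–carbinol bond of ketol A5 ([(3S)-7-(benzyloxy)-2-hydroxy-5-methoxy-3,4-dimethyl-1-oxo-2,3-dihydro-1H-inden-2-yl]methyl 2,4-bis(benzyloxy)-3,5,6-trimethylbenzoate), and the resulting keto acid would close to tri-O-benzyl lactol A4.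
- Merits: C1 is introduced by an intramolecular Friedel–Crafts acylation with no regiochemical question, C4 is never α to a carbonyl until the last oxidation, and the key step closes the lactol ring itself. On these points it is at least as good as the chosen plan.
- Weak points: the quaternary ketol carbon needs two successive α-functionalisations of the indanone. The neopentyl-type primary alcohol must then be esterified with the di-ortho-substituted acid as acyl donor. The cleavage uses a strong acid oxidant on a product prone to dehydration.
- What the chosen plan sets against it: no quaternary centre has to be built, the ester bond forms with the acid as nucleophile, and the last step is a neutral hydrogenolysis.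

**Alternative 3:** Ring B would be made by a Danheiser benzannulation. Irradiation of diazo ketoester A7 (benzyl (4E)-2-diazo-4-methyl-3-oxohex-4-enoate) gives a vinylketene by Wolff rearrangement, which combines with siloxyalkyne A8 (triisopropyl(prop-1-yn-1-yloxy)silane) to give phenol A6 (benzyl 4-hydroxy-3,5,6-trimethyl-2-[(triisopropylsilyl)oxy]benzoate).
- Merits: a hexasubstituted benzene is assembled with full regiocontrol and with its two phenols differentiated, which the chosen route does not achieve.
- Weak points: that differentiation is not needed here. The sequence needs diazo transfer, photolysis and a sensitive siloxyalkyne, where four routine steps from commercial 13 suffice. It solves none of the real problems (C4, the lactol, the hindered ester bond).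
- Comparison: it could feed any of the other plans but cannot replace them, and the route from 13 is shorter.

Key step: step 15

Assumptions:
- The 3R configuration of the lactol is taken to be the thermodynamic one. The peri C5 methyl holds the C4 methyl pseudo-axial, and the anomeric hydroxyl sits axial and trans to it.
- (S)-Tol-BINAP is written in step 4. The ligand enantiomer to be used is the one that gives (3R)-5, and the antipode is taken if the established sense of induction for β-aryl enethioates requires it.
- The stabilised ylide of step 3 is a known shelf-stable reagent (from S-ethyl bromothioacetate and PPh3) and is treated as a reagent.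

## Route

Step 1
Reactants: 1 3,5-dimethoxybenzaldehyde
Product: 2 2-bromo-3,5-dimethoxybenzaldehyde
Conditions: NBS, MeCN, 0 °C to rt
Reagents that add atoms: N-bromosuccinimide, O=C1CCC(=O)N1Br
Why: Electrophilic aromatic bromination; the position next to the formyl group is para to one methoxy group and ortho to the other and should react in preference to the more hindered position between the two methoxy groups.

Step 2
Reactants: 2 2-bromo-3,5-dimethoxybenzaldehyde
Product: 3 3,5-dimethoxy-2-methylbenzaldehyde
Conditions: MeB(OH)2, Pd(dppf)Cl2 (5 mol %), K2CO3, dioxane/H2O, 90 °C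
Reagents that add atoms: methylboronic acid, CB(O)O
Why: Suzuki–Miyaura methylation; zerovalent palladium inserts into the C–Br bond and methyl is transferred from boron, leaving the aldehyde untouched.

Step 3
Reactants: 3 3,5-dimethoxy-2-methylbenzaldehyde
Product: 4 S-ethyl (2E)-3-(3,5-dimethoxy-2-methylphenyl)prop-2-enethioate
Conditions: Ph3P=CHC(O)SEt, CH2Cl2, reflux
Reagents that add atoms: S-ethyl 2-(triphenylphosphoranylidene)ethanethioate, CCSC(=O)C=P(c1ccccc1)(c1ccccc1)c1ccccc1
Why: Wittig olefination with a stabilised ylide should give the E alkene; the thioester is chosen because it is the acceptor class that takes methyl Grignard reagents cleanly in the next step.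

Step 4
Reactants: 4 S-ethyl (2E)-3-(3,5-dimethoxy-2-methylphenyl)prop-2-enethioate
Product: 5 S-ethyl (3R)-3-(3,5-dimethoxy-2-methylphenyl)butanethioate
Conditions: MeMgBr, CuI (3 mol %), (S)-Tol-BINAP (3.3 mol %), t-BuOMe, −70 °C
Reagents that add atoms: methylmagnesium bromide, C[Mg]Br
Why: Copper-catalysed asymmetric conjugate addition of a Grignard reagent to an α,β-unsaturated thioester; the chiral bisphosphine on monovalent copper selects the alkene face and sets C4 (3R here, 4S in the target), and the low temperature suppresses 1,2-addition.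

Step 5
Reactants: 5 S-ethyl (3R)-3-(3,5-dimethoxy-2-methylphenyl)butanethioate
Product: 6 S-ethyl (3R)-3-(2-formyl-3,5-dimethoxy-6-methylphenyl)butanethioate
Conditions: Cl2CHOMe, TiCl4, CH2Cl2, −78 to 0 °C; then H2O
Reagents that add atoms: dichloromethyl methyl ether, COC(Cl)Cl; water, O
Why: Rieche formylation; C8a is para to the C6 methoxy and ortho to the C8 methoxy, whereas C7 lies between two methoxy groups, so C8a should be attacked. No ketone is present yet, so the new aldehyde has no partner for cyclocondensation and C4 is not enolisable.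

Step 6
Reactants: 6 S-ethyl (3R)-3-(2-formyl-3,5-dimethoxy-6-methylphenyl)butanethioate
Product: 7 2-[(2R)-4-(ethylsulfanyl)-4-oxobutan-2-yl]-4,6-dimethoxy-3-methylbenzoic acid
Conditions: NaClO2, NaH2PO4, 2-methyl-2-butene, t-BuOH/H2O, rt
Reagents that add atoms: sodium chlorite, [Na+].[O-]Cl=O
Why: Pinnick oxidation of an aryl aldehyde; the alkene scavenger removes hypochlorous acid before it can chlorinate the electron-rich ring or touch the thioester.

Step 7
Reactants: 7 2-[(2R)-4-(ethylsulfanyl)-4-oxobutan-2-yl]-4,6-dimethoxy-3-methylbenzoic acid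
Product: 8 2-[(2R)-4-(ethylsulfanyl)-4-oxobutan-2-yl]-6-hydroxy-4-methoxy-3-methylbenzoic acid
Conditions: BCl3, CH2Cl2, −78 to 0 °C; then H2O
Reagents that add atoms: none
Why: Chelation-controlled ether cleavage; boron bound to the carboxyl activates only the ortho (C8) methoxy group, so the C6 methoxy group should survive and the two ring oxygens become differentiated.

Step 8
Reactants: 8 2-[(2R)-4-(ethylsulfanyl)-4-oxobutan-2-yl]-6-hydroxy-4-methoxy-3-methylbenzoic acid
Product: 9 benzyl 6-(benzyloxy)-2-[(2R)-4-(ethylsulfanyl)-4-oxobutan-2-yl]-4-methoxy-3-methylbenzoate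
Conditions: BnBr, K2CO3, DMF, 50 °C
Reagents that add atoms: benzyl bromide, BrCc1ccccc1
Why: Williamson-type O-alkylation of the carboxylate and the phenoxide in one operation; the hindered acid is esterified through its oxygen, so its crowding does not matter.

Step 9
Reactants: 9 benzyl 6-(benzyloxy)-2-[(2R)-4-(ethylsulfanyl)-4-oxobutan-2-yl]-4-methoxy-3-methylbenzoate
Product: 10 benzyl 6-(benzyloxy)-4-methoxy-3-methyl-2-[(2R)-4-oxobutan-2-yl]benzoate
Conditions: i-Bu2AlH, CH2Cl2, −78 °C; aq. potassium sodium tartrate
Reagents that add atoms: none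
Why: Partial reduction of a thioester to the aldehyde through a tetrahedral aluminium hemithioacetal that is stable at −78 °C; the 2,6-disubstituted benzyl benzoate is too hindered to react at this temperature.

Step 10
Reactants: 10 benzyl 6-(benzyloxy)-4-methoxy-3-methyl-2-[(2R)-4-oxobutan-2-yl]benzoate
Product: 12 benzyl 6-(benzyloxy)-2-[(2R)-but-3-yn-2-yl]-4-methoxy-3-methylbenzoate, via enol nonaflate 11 (not isolated)
Conditions: C4F9SO2F, t-BuN=P(pyrrolidin-1-yl)3, DMF, −20 °C to rt
Reagents that add atoms: none
Why: One-pot enol nonaflate formation and β-elimination turns CH2–CHO into C≡CH without changing the carbon count. The phosphazene base is non-nucleophilic and should be too weak to remove the propargylic C4–H, whose benzylic stabilisation is switched off by the two ortho substituents, so C4 should be retained.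

Step 11
Reactants: 13 methyl 2,4-dihydroxy-3,6-dimethylbenzoate
Product: 14 methyl 3-formyl-4,6-dihydroxy-2,5-dimethylbenzoate
Conditions: Cl2CHOMe, TiCl4, CH2Cl2, 0 °C; then aq. HCl
Reagents that add atoms: dichloromethyl methyl ether, COC(Cl)Cl; water, O
Why: Rieche formylation of a phenol at its only free ring position, which is ortho and para to the two hydroxyl groups.

Step 12
Reactants: 14 methyl 3-formyl-4,6-dihydroxy-2,5-dimethylbenzoate
Product: 15 methyl 2,4-dihydroxy-3,5,6-trimethylbenzoate
Conditions: Et3SiH, CF3CO2H, CH2Cl2, rt
Reagents that add atoms: none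
Why: Ionic hydrogenation; the protonated hydroxybenzaldehyde is reduced by hydride transfer through the phenol-stabilised benzylic cation to the methyl group.

Step 13
Reactants: 15 methyl 2,4-dihydroxy-3,5,6-trimethylbenzoate
Product: 16 methyl 2,4-bis(benzyloxy)-3,5,6-trimethylbenzoate
Conditions: BnBr, K2CO3, DMF, 70 °C
Reagents that add atoms: benzyl bromide, BrCc1ccccc1
Why: Williamson ether synthesis; heating is needed for the hydrogen-bonded hydroxyl next to the ester, and benzyl is chosen so that all protecting groups leave together in step 16.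

Step 14
Reactants: 16 methyl 2,4-bis(benzyloxy)-3,5,6-trimethylbenzoate
Product: 17 2,4-bis(benzyloxy)-3,5,6-trimethylbenzoic acid
Conditions: KOH, DMSO/H2O, 100 °C; then aq. HCl
Reagents that add atoms: potassium hydroxide, [K+].[OH-]
Why: Saponification of a di-ortho-substituted benzoate, which needs poorly solvated hydroxide in DMSO; the benzyl ethers are stable to base.

Step 15
Reactants: 12 benzyl 6-(benzyloxy)-2-[(2R)-but-3-yn-2-yl]-4-methoxy-3-methylbenzoate; 17 2,4-bis(benzyloxy)-3,5,6-trimethylbenzoic acid; 18 8-methylquinoline N-oxide
Product: 19 benzyl 6-(benzyloxy)-2-[(2S)-4-{[2,4-bis(benzyloxy)-3,5,6-trimethylbenzoyl]oxy}-3-oxobutan-2-yl]-4-methoxy-3-methylbenzoate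
Conditions: [(1-Ad)2(2-morpholinophenyl)P]AuNTf2 (5 mol %), 17 (1.5 equiv), 18 (1.3 equiv, added over 4 h), PhCl, rt
Reagents that add atoms: none
Why: The cationic monovalent gold centre binds the terminal alkyne of 12 and the N-oxide oxygen of 18 adds to the internal carbon C3; loss of 8-methylquinoline from the vinylgold adduct leaves an α-oxo gold carbene at C9. Acid 17 captures this carbene by O–H insertion, so the C3 carbonyl and the C9–O ester bond form in one operation. The closest known reaction type is the gold-catalysed intermolecular oxidation of terminal alkynes by quinoline N-oxides with carboxylic acid capture to give α-acyloxy methyl ketones. No ring is closed and no stereocentre is created; C4 is carried through because the only base present is 8-methylquinoline buffered by excess acid, and enolisation towards C4 is hindered by the di-ortho-substituted aryl group (the descriptor changes from R to S only through the priority rules). Regioselectivity (oxygen to C3, acyloxy to C9) follows from the polarisation of a terminal alkyne on gold. Chemoselectivity for acid capture over a second oxidation of the carbene rests on the P,N-ligand, which tempers the electrophilicity of the carbene, on slow addition of 18 and on an excess of 17. Intramolecular capture is closed off by the substrate: both ring positions ortho to the side chain (C5 and C8a) are substituted and every hydroxyl group except the carboxyl of 17 is benzylated. The di-ortho substitution of 17 is no handicap because the acid reacts through its oxygen as a nucleophile and not as an acyl donor.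

Step 16
Reactants: 19 benzyl 6-(benzyloxy)-2-[(2S)-4-{[2,4-bis(benzyloxy)-3,5,6-trimethylbenzoyl]oxy}-3-oxobutan-2-yl]-4-methoxy-3-methylbenzoate
Product: 21 [(3R,4S)-3,8-dihydroxy-6-methoxy-4,5-dimethyl-1-oxo-3,4-dihydro-1H-isochromen-3-yl]methyl 2,4-dihydroxy-3,5,6-trimethylbenzoate, via keto acid 20 (not isolated)
Conditions: H2 (1 atm), Pd/C, EtOAc, rt
Reagents that add atoms: none
Why: Hydrogenolysis removes the three benzyl ethers and the benzyl ester; the freed C1 carboxyl adds to the C3 ketone and closes the six-membered lactol (6-exo-trig). The neutral medium should leave C4 untouched, and C3 settles under thermodynamic control with the hydroxyl axial and trans to the C4 methyl (3R).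

## Compound list

1 | 3,5-dimethoxybenzaldehyde | COc1cc(OC)cc(C=O)c1 | starting material
2 | 2-bromo-3,5-dimethoxybenzaldehyde | COc1cc(OC)c(Br)c(C=O)c1 | intermediate
3 | 3,5-dimethoxy-2-methylbenzaldehyde | COc1cc(OC)c(C)c(C=O)c1 | intermediate
4 | S-ethyl (2E)-3-(3,5-dimethoxy-2-methylphenyl)prop-2-enethioate | CCSC(=O)/C=C/c1cc(OC)cc(OC)c1C | intermediate
5 | S-ethyl (3R)-3-(3,5-dimethoxy-2-methylphenyl)butanethioate | COc1cc(OC)cc(c1C)[C@H](C)CC(=O)SCC | intermediate
6 | S-ethyl (3R)-3-(2-formyl-3,5-dimethoxy-6-methylphenyl)butanethioate | COc1cc(OC)c(C=O)c(c1C)[C@H](C)CC(=O)SCC | intermediate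
7 | 2-[(2R)-4-(ethylsulfanyl)-4-oxobutan-2-yl]-4,6-dimethoxy-3-methylbenzoic acid | COc1cc(OC)c(C(=O)O)c(c1C)[C@H](C)CC(=O)SCC | intermediate
8 | 2-[(2R)-4-(ethylsulfanyl)-4-oxobutan-2-yl]-6-hydroxy-4-methoxy-3-methylbenzoic acid | COc1cc(O)c(C(=O)O)c(c1C)[C@H](C)CC(=O)SCC | intermediate
9 | benzyl 6-(benzyloxy)-2-[(2R)-4-(ethylsulfanyl)-4-oxobutan-2-yl]-4-methoxy-3-methylbenzoate | COc1cc(OCc2ccccc2)c(C(=O)OCc2ccccc2)c(c1C)[C@H](C)CC(=O)SCC | intermediate
10 | benzyl 6-(benzyloxy)-4-methoxy-3-methyl-2-[(2R)-4-oxobutan-2-yl]benzoate | COc1cc(OCc2ccccc2)c(C(=O)OCc2ccccc2)c(c1C)[C@H](C)CC=O | intermediate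
11 | benzyl 6-(benzyloxy)-4-methoxy-3-methyl-2-[(2R)-4-(nonafluorobutane-1-sulfonyloxy)but-3-en-2-yl]benzoate (E/Z mixture, not isolated) | COc1cc(OCc2ccccc2)c(C(=O)OCc2ccccc2)c(c1C)[C@H](C)C=COS(=O)(=O)C(F)(F)C(F)(F)C(F)(F)C(F)(F)F | intermediate
12 | benzyl 6-(benzyloxy)-2-[(2R)-but-3-yn-2-yl]-4-methoxy-3-methylbenzoate | COc1cc(OCc2ccccc2)c(C(=O)OCc2ccccc2)c(c1C)[C@H](C)C#C | intermediate
13 | methyl 2,4-dihydroxy-3,6-dimethylbenzoate | COC(=O)c1c(C)cc(O)c(C)c1O | starting material
14 | methyl 3-formyl-4,6-dihydroxy-2,5-dimethylbenzoate | COC(=O)c1c(C)c(C=O)c(O)c(C)c1O | intermediate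
15 | methyl 2,4-dihydroxy-3,5,6-trimethylbenzoate | COC(=O)c1c(C)c(C)c(O)c(C)c1O | intermediate
16 | methyl 2,4-bis(benzyloxy)-3,5,6-trimethylbenzoate | COC(=O)c1c(C)c(C)c(OCc2ccccc2)c(C)c1OCc1ccccc1 | intermediate
17 | 2,4-bis(benzyloxy)-3,5,6-trimethylbenzoic acid | OC(=O)c1c(C)c(C)c(OCc2ccccc2)c(C)c1OCc1ccccc1 | intermediate
18 | 8-methylquinoline N-oxide | Cc1cccc2ccc[n+]([O-])c12 | starting material
19 | benzyl 6-(benzyloxy)-2-[(2S)-4-{[2,4-bis(benzyloxy)-3,5,6-trimethylbenzoyl]oxy}-3-oxobutan-2-yl]-4-methoxy-3-methylbenzoate | COc1cc(OCc2ccccc2)c(C(=O)OCc2ccccc2)c(c1C)[C@H](C)C(=O)COC(=O)c2c(C)c(C)c(OCc3ccccc3)c(C)c2OCc2ccccc2 | intermediate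
20 | 2-[(2S)-4-[(2,4-dihydroxy-3,5,6-trimethylbenzoyl)oxy]-3-oxobutan-2-yl]-6-hydroxy-4-methoxy-3-methylbenzoic acid (not isolated) | COc1cc(O)c(C(=O)O)c(c1C)[C@H](C)C(=O)COC(=O)c2c(C)c(C)c(O)c(C)c2O | intermediate
21 | [(3R,4S)-3,8-dihydroxy-6-methoxy-4,5-dimethyl-1-oxo-3,4-dihydro-1H-isochromen-3-yl]methyl 2,4-dihydroxy-3,5,6-trimethylbenzoate | COc1cc(O)c2c(c1C)[C@H](C)[C@](O)(COC(=O)c1c(C)c(C)c(O)c(C)c1O)OC2=O | target

## Step count and least certain steps

Total: 16 steps. Longest linear sequence: 12 steps (steps 1 to 10, 15 and 16). Acid 17 is made in 4 steps (11 to 14).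

**Step 15 (key step).** Three processes could compete:
- reversible addition of the neighbouring C1 ester carbonyl to the gold-activated alkyne, followed by loss of benzyl or by hydration;
- a second oxidation of the C9 carbene by the N-oxide;
- slow capture of the carbene by the bulky acid.

The fallback avoids any carbene and keeps the acid as the nucleophile. It sets out from 12 and returns at 19. Semi-hydrogenation (H2, Pd/CaCO3 poisoned with Pb(OAc)2, quinoline) should give benzyl 6-(benzyloxy)-2-[(2R)-but-3-en-2-yl]-4-methoxy-3-methylbenzoate F1. Dihydroxylation (OsO4 cat., NMO, kept neutral so that the secondary hydroxyl does not lactonise onto the C1 ester) should give benzyl 6-(benzyloxy)-2-[(2S)-3,4-dihydroxybutan-2-yl]-4-methoxy-3-methylbenzoate F2 as a mixture of carbinol epimers. Mitsunobu esterification of the primary hydroxyl with 17 (PPh3, DIAD) should give benzyl 6-(benzyloxy)-2-[(2S)-4-{[2,4-bis(benzyloxy)-3,5,6-trimethylbenzoyl]oxy}-3-hydroxybutan-2-yl]-4-methoxy-3-methylbenzoate F3. Oxidation of the secondary alcohol with Dess–Martin periodinane converges both epimers on 19.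

**Step 10.** Three things could go wrong:
- base-induced propargyl–allenyl isomerisation with loss of the C4 configuration;
- slow syn-elimination of the E enol nonaflate;
- attack of the aldehyde enolate on the ortho benzyl ester before it is sulfonylated.

The fallback replaces the equilibrating one-pot procedure by a two-step sequence in which the enol sulfonate is made without strong base and the elimination is kinetic and irreversible. It sets out from 10 and returns at 12. Tf2O with 2,6-di-tert-butyl-4-methylpyridine should give benzyl 6-(benzyloxy)-4-methoxy-3-methyl-2-[(2R)-4-(trifluoromethanesulfonyloxy)but-3-en-2-yl]benzoate F4, which is isolated. Treatment with LiN(i-Pr)2 (2.2 equiv, THF, −78 °C) eliminates triflate and stores the alkyne at once as its lithium acetylide, in which the propargylic position is no longer acidic. Protonation gives 12.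

**Step 4.** The ortho methyl group could lower the rate and the facial selectivity of the copper-catalysed addition, and 1,2-addition of the Grignard reagent could intervene. The fallback replaces catalyst control by auxiliary control. It sets out from 3 and returns at 5. Doebner–Knoevenagel condensation with malonic acid (pyridine, piperidine) should give (2E)-3-(3,5-dimethoxy-2-methylphenyl)prop-2-enoic acid F5. Activation with pivaloyl chloride and coupling with (4R)-4-phenyl-1,3-oxazolidin-2-one (Et3N, LiCl) should give (4R)-3-[(2E)-3-(3,5-dimethoxy-2-methylphenyl)prop-2-enoyl]-4-phenyl-1,3-oxazolidin-2-one F6. Addition of MeMgBr with CuBr·SMe2 to the chelated s-cis imide, anti to the phenyl group, is expected to give (4R)-3-[(3R)-3-(3,5-dimethoxy-2-methylphenyl)butanoyl]-4-phenyl-1,3-oxazolidin-2-one F7; the antipodal auxiliary is used if the sense proves opposite. EtSLi then displaces the auxiliary and gives 5.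

**Step 5.** Formylation could occur partly at C7 between the two methoxy groups, or be slowed by the adjacent branched side chain. The fallback uses a halogenation, which is more strongly para-directed, and brings in C1 by carbonylation. It sets out from 5 and returns at 7, so step 6 is not needed. Iodination with N-iodosuccinimide (MeCN, rt) should give S-ethyl (3R)-3-(2-iodo-3,5-dimethoxy-6-methylphenyl)butanethioate F8. Palladium-catalysed hydroxycarbonylation with an in situ carbon monoxide source (Pd2(dba)3, HCO2Li, Ac2O, i-Pr2NEt, LiCl, DMF, 80 °C) then gives acid 7.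

## Further compounds

F1 | step 15 | benzyl 6-(benzyloxy)-2-[(2R)-but-3-en-2-yl]-4-methoxy-3-methylbenzoate | COc1cc(OCc2ccccc2)c(C(=O)OCc2ccccc2)c(c1C)[C@H](C)C=C
F2 | step 15 | benzyl 6-(benzyloxy)-2-[(2S)-3,4-dihydroxybutan-2-yl]-4-methoxy-3-methylbenzoate (carbinol epimers) | COc1cc(OCc2ccccc2)c(C(=O)OCc2ccccc2)c(c1C)[C@H](C)C(O)CO
F3 | step 15 | benzyl 6-(benzyloxy)-2-[(2S)-4-{[2,4-bis(benzyloxy)-3,5,6-trimethylbenzoyl]oxy}-3-hydroxybutan-2-yl]-4-methoxy-3-methylbenzoate (carbinol epimers) | COc1cc(OCc2ccccc2)c(C(=O)OCc2ccccc2)c(c1C)[C@H](C)C(O)COC(=O)c2c(C)c(C)c(OCc3ccccc3)c(C)c2OCc2ccccc2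
F4 | step 10 | benzyl 6-(benzyloxy)-4-methoxy-3-methyl-2-[(2R)-4-(trifluoromethanesulfonyloxy)but-3-en-2-yl]benzoate (E/Z mixture) | COc1cc(OCc2ccccc2)c(C(=O)OCc2ccccc2)c(c1C)[C@H](C)C=COS(=O)(=O)C(F)(F)F
F5 | step 4 | (2E)-3-(3,5-dimethoxy-2-methylphenyl)prop-2-enoic acid | OC(=O)/C=C/c1cc(OC)cc(OC)c1C
F6 | step 4 | (4R)-3-[(2E)-3-(3,5-dimethoxy-2-methylphenyl)prop-2-enoyl]-4-phenyl-1,3-oxazolidin-2-one | O=C1OC[C@@H](c2ccccc2)N1C(=O)/C=C/c1cc(OC)cc(OC)c1C
F7 | step 4 | (4R)-3-[(3R)-3-(3,5-dimethoxy-2-methylphenyl)butanoyl]-4-phenyl-1,3-oxazolidin-2-one | O=C1OC[C@@H](c2ccccc2)N1C(=O)C[C@@H](C)c1cc(OC)cc(OC)c1C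
F8 | step 5 | S-ethyl (3R)-3-(2-iodo-3,5-dimethoxy-6-methylphenyl)butanethioate | COc1cc(OC)c(I)c(c1C)[C@H](C)CC(=O)SCC
A1 | alternative 1 | benzyl 6-[(1S)-1-[(4R)-2,2-dimethyl-1,3-dioxolan-4-yl]ethyl]-2-hydroxy-4-methoxy-5-methylbenzoate | COc1cc(O)c(C(=O)OCc2ccccc2)c(c1C)[C@H](C)[C@@H]1COC(C)(C)O1
A2 | alternative 1 | 1,3-dimethoxy-1-(trimethylsilyloxy)penta-1,3-diene | COC(O[Si](C)(C)C)=CC(OC)=CC
A3 | alternative 1 | benzyl (4S)-4-[(4R)-2,2-dimethyl-1,3-dioxolan-4-yl]pent-2-ynoate | O=C(OCc1ccccc1)C#C[C@H](C)[C@@H]1COC(C)(C)O1
A4 | alternative 2 | [(3R,4S)-8-(benzyloxy)-3-hydroxy-6-methoxy-4,5-dimethyl-1-oxo-3,4-dihydro-1H-isochromen-3-yl]methyl 2,4-bis(benzyloxy)-3,5,6-trimethylbenzoate | COc1cc(OCc2ccccc2)c2c(c1C)[C@H](C)[C@](O)(COC(=O)c1c(C)c(C)c(OCc3ccccc3)c(C)c1OCc1ccccc1)OC2=O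
A5 | alternative 2 | [(3S)-7-(benzyloxy)-2-hydroxy-5-methoxy-3,4-dimethyl-1-oxo-2,3-dihydro-1H-inden-2-yl]methyl 2,4-bis(benzyloxy)-3,5,6-trimethylbenzoate (either configuration at the carbinol carbon) | COc1cc(OCc2ccccc2)c2c(c1C)[C@H](C)C(O)(COC(=O)c1c(C)c(C)c(OCc3ccccc3)c(C)c1OCc1ccccc1)C2=O
A6 | alternative 3 | benzyl 4-hydroxy-3,5,6-trimethyl-2-[(triisopropylsilyl)oxy]benzoate | Cc1c(C)c(C(=O)OCc2ccccc2)c(O[Si](C(C)C)(C(C)C)C(C)C)c(C)c1O
A7 | alternative 3 | benzyl (4E)-2-diazo-4-methyl-3-oxohex-4-enoate | C/C=C(\C)C(=O)C(=[N+]=[N-])C(=O)OCc1ccccc1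
A8 | alternative 3 | triisopropyl(prop-1-yn-1-yloxy)silane | CC#CO[Si](C(C)C)(C(C)C)C(C)C
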